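A direct plan would condense 2-hydroxy-3,4,6-trimethoxyacetophenone A1 with 3,4,5-tris(benzyloxy)benzaldehyde A2 to the chalcone A3, close ring C by Algar–Flynn–Oyamada oxidation to the flavonol A4, methylate O3 to the tetramethyl ether A5, oxidise ring A with (NH4)2Ce(NO3)6 to the 5,8-quinone A6, and finish by hydrogenation.
- The peroxide ring closure of A3 would be weak: a 6'-methoxy group twists the enone and is known to divert such chalcones to five-membered closure (aurones), so the pyranone would be made in the least controlled step.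
- Carrying O5 and O8 as methyl ethers, then demethylating A5 oxidatively and reducing again, would be three protecting-group and redox events that build nothing. The oxidant would also meet the tris(benzyloxy)phenyl ring brought in with A2 and an enol ether, and would leave the very electrophilic quinone A6 late in the route.
- Access to A1 would rest on a Lewis acid cleaving exactly one of four aryl methyl ethers.

**Retrosynthetic overview**

- Key disconnection: the aryl ether bond O1–C8a of ring C. A 1-(2,5-dihydroxy-4-methoxyphenyl)-1,3-diketone is dehydrogenated to its 2-acyl-1,4-benzoquinone, and the diketone enol oxygen adds to the quinone carbon next to the acyl group.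
- Feature used: in ring A, O5 and O8 are para (a hydroquinone), C4a carries the C4 carbonyl, and C8a (neighbour of C4a, ortho to C8–OH) carries O1. This is the pattern that nucleophilic addition to an acylquinone followed by re-aromatisation produces.
- Earlier disconnections: C2–C3 by C-acylation of an ω-methoxyketone polyanion with a protected galloyl imidazolide, and C4–C4a by Friedel–Crafts acylation of methoxyhydroquinone with methoxyacetic acid.
- Ring order: rings A and B are bought; ring C is the only ring made and it closes last, at O1–C8a and not at O1–C2.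
- Weak steps avoided by design: there is no chalcone, so no aurone pathway. O5 and O8 are never protected, because they are the quinone carbonyls of the key intermediate. No methyl ether has to be cleaved selectively. Only ring B carries protecting groups (MOM), removed by acid at the end.

Key step: step 4

Remark: 8 and 9 are drawn as diketo tautomers; their single methine stereocentre is enolisable, would form racemic and disappears in step 4. The target has no stereocentre.

**Route**

Step 1
Reactants: 1 gallic acid (3,4,5-trihydroxybenzoic acid)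
Product: 3 3,4,5-tris(methoxymethoxy)benzoic acid, via methoxymethyl ester 2 (not isolated)
Conditions: MOMCl (5 equiv), i-Pr2NEt (6 equiv), DMF, 0 °C to rt; aqueous work-up; then NaOH (2 M aq), MeOH/THF, rt; cold 1 M HCl to pH 4
Reagents that add atoms: chloromethyl methyl ether, COCCl; sodium hydroxide, [Na+].[OH-]
Why: Williamson O-alkylation of the three phenols and the carboxylate with the reactive alpha-chloro ether, followed by saponification, which should cleave only the ester-type methoxymethyl group because aryl MOM acetals are inert to hydroxide.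

Step 2
Reactants: 4 2-methoxybenzene-1,4-diol (methoxyhydroquinone); 5 methoxyacetic acid
Product: 6 1-(2,5-dihydroxy-4-methoxyphenyl)-2-methoxyethan-1-one
Conditions: BF3·OEt2 (5 equiv, neat), 85 °C, argon; then ice-water
Reagents that add atoms: none
Why: Friedel–Crafts acylation by the BF3-activated acid (O-acylation, then Fries shift), directed to the one ring position that is ortho to a hydroxyl and para to the methoxy group, with the ortho-hydroxyketone held as its difluoroboron chelate, which should block a second acylation until the aqueous work-up.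

Step 3
Reactants: 3 3,4,5-tris(methoxymethoxy)benzoic acid; 6 1-(2,5-dihydroxy-4-methoxyphenyl)-2-methoxyethan-1-one
Product: 8 1-(2,5-dihydroxy-4-methoxyphenyl)-2-methoxy-3-[3,4,5-tris(methoxymethoxy)phenyl]propane-1,3-dione, via acyl imidazolide 7 (not isolated)
Conditions: 3, CDI (1.05 equiv), THF, rt; separately 6, LiN(SiMe3)2 (5.2 equiv), THF, −78 to −20 °C; add 7 at −78 °C, then to rt; AcOH quench at 0 °C; argon throughout
Reagents that add atoms: none
Why: Claisen-type C-acylation of the lithium trianion of an unprotected hydroxyacetophenone (both phenoxides and the ketone enolate), in which the enolate carbon should be the most nucleophilic site and the diketonate formed resists a second acylation, while the mild acetic acid quench keeps the MOM ethers and avoids dehydrative closure of 8 through its 2'-hydroxyl.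

Step 4
Reactants: 8 1-(2,5-dihydroxy-4-methoxyphenyl)-2-methoxy-3-[3,4,5-tris(methoxymethoxy)phenyl]propane-1,3-dione
Product: 10 5,8-dihydroxy-3,7-dimethoxy-2-[3,4,5-tris(methoxymethoxy)phenyl]-4H-chromen-4-one, via acylquinone 9 (not isolated)
Conditions: Ag2O (1.0 equiv), Na2SO4, CH2Cl2, 0 °C to rt, dark, argon; filter through Celite; 2,6-lutidine (0.2 equiv), rt
Reagents that add atoms: none
Why: Proposed new method: Ag2O should dehydrogenate the hydroquinone of 8 to the 2-acyl-1,4-benzoquinone 9, in which the ring carbon next to the acyl-bearing carbon (the future C8a) is the beta carbon of both the quinone enone and the exocyclic ketone; the enol oxygen of the 1,3-diketone adds to it and enolisation re-aromatises ring A, so that O1–C8a is formed at a C–H bond and O5 and O8 return as free hydroxyls, the net change being loss of H2 from 8. The closest known reaction type is the regioselective addition of oxygen, nitrogen and sulfur nucleophiles to C3 of 2-acyl-1,4-benzoquinones and its intramolecular form, the closure of 2-(2-hydroxybenzoyl)-1,4-benzoquinones to 1,4-dioxygenated xanthones; a diketone enol as the oxygen nucleophile, giving a flavone, is the new element. Ring C closes in a 6-endo-trig oxa-Michael mode and no stereocentre is formed. The selectivity needed is closure at C8a instead of the ordinary dehydrative closure through the 2'-hydroxyl (which would give the 6-hydroxy-7-methoxy isomer) and instead of carbon attack: in 9 both phenols are masked as quinone carbonyls, addition of the enol to the adjacent quinone carbonyl is reversible, and attack by the central carbon would need a four-membered ring. With one equivalent of oxidant, any product that is oxidised further by 9 should be returned by the 8 released in that exchange, because only 9 is consumed irreversibly.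

Step 5
Reactants: 10 5,8-dihydroxy-3,7-dimethoxy-2-[3,4,5-tris(methoxymethoxy)phenyl]-4H-chromen-4-one
Product: 11 5,8-dihydroxy-3,7-dimethoxy-2-(3,4,5-trihydroxyphenyl)-4H-chromen-4-one (the target)
Conditions: HCl (1 M in degassed MeOH), 40 °C, argon; evaporate
Reagents that add atoms: none
Why: acid-catalysed transacetalisation of the three aryl MOM ethers to methanol, under which aryl and enol methyl ethers are stable and which is far too mild for a Wessely–Moser ring opening, while the acidic, oxygen-free medium should protect the hydroquinone and pyrogallol units from autoxidation.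

**Compound list**

1 | gallic acid (3,4,5-trihydroxybenzoic acid) | OC(=O)c1cc(O)c(O)c(O)c1 | starting material
2 | methoxymethyl 3,4,5-tris(methoxymethoxy)benzoate (formed in the flask) | COCOC(=O)c1cc(OCOC)c(OCOC)c(OCOC)c1 | intermediate
3 | 3,4,5-tris(methoxymethoxy)benzoic acid | COCOc1cc(C(=O)O)cc(OCOC)c1OCOC | intermediate
4 | 2-methoxybenzene-1,4-diol (methoxyhydroquinone) | COc1cc(O)ccc1O | starting material
5 | methoxyacetic acid | COCC(=O)O | starting material
6 | 1-(2,5-dihydroxy-4-methoxyphenyl)-2-methoxyethan-1-one | COCC(=O)c1cc(O)c(OC)cc1O | intermediate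
7 | (1H-imidazol-1-yl)[3,4,5-tris(methoxymethoxy)phenyl]methanone (acyl imidazolide, formed in the flask) | COCOc1cc(C(=O)n2ccnc2)cc(OCOC)c1OCOC | intermediate
8 | 1-(2,5-dihydroxy-4-methoxyphenyl)-2-methoxy-3-[3,4,5-tris(methoxymethoxy)phenyl]propane-1,3-dione (racemic, enolisable) | COCOc1cc(C(=O)C(OC)C(=O)c2cc(O)c(OC)cc2O)cc(OCOC)c1OCOC | intermediate
9 | 2-methoxy-5-{2-methoxy-3-oxo-3-[3,4,5-tris(methoxymethoxy)phenyl]propanoyl}cyclohexa-2,5-diene-1,4-dione (acylquinone, formed in the flask) | COCOc1cc(C(=O)C(OC)C(=O)C2=CC(=O)C(OC)=CC2=O)cc(OCOC)c1OCOC | intermediate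
10 | 5,8-dihydroxy-3,7-dimethoxy-2-[3,4,5-tris(methoxymethoxy)phenyl]-4H-chromen-4-one | COc1cc(O)c2c(=O)c(OC)c(-c3cc(OCOC)c(OCOC)c(OCOC)c3)oc2c1O | intermediate
11 | 5,8-dihydroxy-3,7-dimethoxy-2-(3,4,5-trihydroxyphenyl)-4H-chromen-4-one (5,8,3',4',5'-pentahydroxy-3,7-dimethoxyflavone) | COc1cc(O)c2c(=O)c(OC)c(-c3cc(O)c(O)c(O)c3)oc2c1O | target

**Step count and risks**

Total steps: 5. Longest linear sequence: 4 (step 1 or step 2, then steps 3, 4, 5).

Steps most likely to fail:

1. Step 4 (proposed new method). The enol oxygen may add too slowly to the acylquinone. Redox exchange between acylquinone and product hydroquinone may over-oxidise the product and stall. The diketone may also close dehydratively through its 2'-hydroxyl before it is oxidised. The fallback uses known chemistry, sets out from 3 and comes back to the route at 11. The imidazolide 7 (from 3 and CDI) would C-acylate the LiN(SiMe3)2 polyanion of commercially available 2-methoxy-1-(2,4,6-trihydroxyphenyl)ethan-1-one F1 to give 2-methoxy-1-(2,4,6-trihydroxyphenyl)-3-[3,4,5-tris(methoxymethoxy)phenyl]propane-1,3-dione F2. Non-acidic cyclodehydration through a 2'-hydroxyl (DBU, pyridine, 90 °C) would give 5,7-dihydroxy-3-methoxy-2-[3,4,5-tris(methoxymethoxy)phenyl]-4H-chromen-4-one F3. MeI (1.0 equiv), K2CO3, acetone would methylate the non-chelated 7-hydroxyl to 5-hydroxy-3,7-dimethoxy-2-[3,4,5-tris(methoxymethoxy)phenyl]-4H-chromen-4-one F4. Elbs persulfate oxidation (K2S2O8, aq KOH, pyridine, 0 °C to rt) would place a sulfate para to the 5-hydroxyl, giving potassium 5-hydroxy-3,7-dimethoxy-4-oxo-2-[3,4,5-tris(methoxymethoxy)phenyl]-4H-chromen-8-yl sulfate F5. Warm HCl in aqueous MeOH would hydrolyse the sulfate and the MOM ethers together to 11.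

2. Step 3. The phenoxides may be O-acylated in place of the enolate carbon, proton transfer may quench the enolate, or the hydroquinone polyanion may be oxidised by traces of air. The fallback sets out from 6 (with 7 made from 3) and comes back at 8. Both phenols of 6 would be aroylated with 7 (2.2 equiv, DBU, THF) to 2-methoxy-5-(methoxyacetyl)-1,4-phenylene bis[3,4,5-tris(methoxymethoxy)benzoate] F6. KOC(CH3)3 in THF at 0 °C would trigger Baker–Venkataraman O-to-C migration of the ortho ester to 4-hydroxy-2-methoxy-5-{2-methoxy-3-oxo-3-[3,4,5-tris(methoxymethoxy)phenyl]propanoyl}phenyl 3,4,5-tris(methoxymethoxy)benzoate F7. K2CO3 in MeOH would remove the remaining aryl ester to give 8.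

3. Step 2. The acylation may stop at the aryl ester, attack another ring carbon, or lose the aliphatic methyl ether to BF3. The fallback sets out from 4 and 5 and comes back at 6. Compound 4 would be benzylated (BnBr, K2CO3, DMF) to 1,4-bis(benzyloxy)-2-methoxybenzene F8, and 5 converted with (COCl)2 to methoxyacetyl chloride F9. Friedel–Crafts acylation of the phenol-free ether (SnCl4, CH2Cl2, −20 °C), para to the methoxy group, would give 1-[2,5-bis(benzyloxy)-4-methoxyphenyl]-2-methoxyethan-1-one F10. Hydrogenolysis (H2, 10% Pd/C, EtOAc) would give 6.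

Further compounds
F1 | step 4 | 2-methoxy-1-(2,4,6-trihydroxyphenyl)ethan-1-one | COCC(=O)c1c(O)cc(O)cc1O
F2 | step 4 | 2-methoxy-1-(2,4,6-trihydroxyphenyl)-3-[3,4,5-tris(methoxymethoxy)phenyl]propane-1,3-dione | COCOc1cc(C(=O)C(OC)C(=O)c2c(O)cc(O)cc2O)cc(OCOC)c1OCOC
F3 | step 4 | 5,7-dihydroxy-3-methoxy-2-[3,4,5-tris(methoxymethoxy)phenyl]-4H-chromen-4-one | COCOc1cc(-c2oc3cc(O)cc(O)c3c(=O)c2OC)cc(OCOC)c1OCOC
F4 | step 4 | 5-hydroxy-3,7-dimethoxy-2-[3,4,5-tris(methoxymethoxy)phenyl]-4H-chromen-4-one | COCOc1cc(-c2oc3cc(OC)cc(O)c3c(=O)c2OC)cc(OCOC)c1OCOC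
F5 | step 4 | potassium 5-hydroxy-3,7-dimethoxy-4-oxo-2-[3,4,5-tris(methoxymethoxy)phenyl]-4H-chromen-8-yl sulfate | COCOc1cc(-c2oc3c(OS(=O)(=O)[O-])c(OC)cc(O)c3c(=O)c2OC)cc(OCOC)c1OCOC.[K+]
F6 | step 3 | 2-methoxy-5-(methoxyacetyl)-1,4-phenylene bis[3,4,5-tris(methoxymethoxy)benzoate] | COCC(=O)c1cc(OC(=O)c2cc(OCOC)c(OCOC)c(OCOC)c2)c(OC)cc1OC(=O)c1cc(OCOC)c(OCOC)c(OCOC)c1
F7 | step 3 | 4-hydroxy-2-methoxy-5-{2-methoxy-3-oxo-3-[3,4,5-tris(methoxymethoxy)phenyl]propanoyl}phenyl 3,4,5-tris(methoxymethoxy)benzoate | COCOc1cc(C(=O)C(OC)C(=O)c2cc(OC(=O)c3cc(OCOC)c(OCOC)c(OCOC)c3)c(OC)cc2O)cc(OCOC)c1OCOC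
F8 | step 2 | 1,4-bis(benzyloxy)-2-methoxybenzene | COc1cc(OCc2ccccc2)ccc1OCc1ccccc1
F9 | step 2 | methoxyacetyl chloride | COCC(=O)Cl
F10 | step 2 | 1-[2,5-bis(benzyloxy)-4-methoxyphenyl]-2-methoxyethan-1-one | COCC(=O)c1cc(OCc2ccccc2)c(OC)cc1OCc1ccccc1
A1 | direct plan | 2-hydroxy-3,4,6-trimethoxyacetophenone | CC(=O)c1c(OC)cc(OC)c(OC)c1O
A2 | direct plan | 3,4,5-tris(benzyloxy)benzaldehyde | O=Cc1cc(OCc2ccccc2)c(OCc2ccccc2)c(OCc2ccccc2)c1
A3 | direct plan | (E)-1-(2-hydroxy-3,4,6-trimethoxyphenyl)-3-[3,4,5-tris(benzyloxy)phenyl]prop-2-en-1-one | COc1cc(OC)c(C(=O)/C=C/c2cc(OCc3ccccc3)c(OCc3ccccc3)c(OCc3ccccc3)c2)c(O)c1OC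
A4 | direct plan | 3-hydroxy-5,7,8-trimethoxy-2-[3,4,5-tris(benzyloxy)phenyl]-4H-chromen-4-one | COc1cc(OC)c2c(=O)c(O)c(-c3cc(OCc4ccccc4)c(OCc4ccccc4)c(OCc4ccccc4)c3)oc2c1OC
A5 | direct plan | 3,5,7,8-tetramethoxy-2-[3,4,5-tris(benzyloxy)phenyl]-4H-chromen-4-one | COc1cc(OC)c2c(=O)c(OC)c(-c3cc(OCc4ccccc4)c(OCc4ccccc4)c(OCc4ccccc4)c3)oc2c1OC
A6 | direct plan | 3,7-dimethoxy-2-[3,4,5-tris(benzyloxy)phenyl]-4H-chromene-4,5,8-trione | COC1=CC(=O)C2=C(OC(c3cc(OCc4ccccc4)c(OCc4ccccc4)c(OCc4ccccc4)c3)=C(OC)C2=O)C1=O
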